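**Strategy.** Ring atoms of the cycloheptenone: C1 (CH bearing 2-oxopropyl), C2 (C=O), C3 (C–CH2OH), C4 (=CH), C5 (CH2), C6 (quaternary), C7 (CH bearing the enol ester). The C2(=O)–C3(CH2OH)=C4 triad is read as a propiolate inserted into the C2–C5 bond of a cyclopentanone (C1, C2, C5, C6, C7) that already carries all three stereocentres. The key step is the [2+2] cycloaddition of its C2=C5 silyl enol ether with ethyl propiolate and electrocyclic opening of the siloxycyclobutene: the five-membered ring grows by two atoms and the ester carbon later becomes CH2OH. This precursor, an allyl-, silylalkynyl-, methyl- and methylpentenyl-substituted cyclopentene silyl ether, comes from (S)-4-silyloxycyclopentenone by three conjugate additions and a kinetic protonation.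

Key step: step 8

Assumption: the target is the enantiomer drawn by the given SMILES, (5S,6S,7R) in cyclohept-2-en-1-one numbering; compound 1 is taken as a purchasable (S)-enantiomer. The atom labels C1–C7 defined above are used for every intermediate.

Step 1
Reactants: 1 (S)-4-[(tert-butyldimethylsilyl)oxy]cyclopent-2-en-1-one; 2 ethynyltrimethylsilane
Product: 5 (3S,4R)-3-[(tert-butyldimethylsilyl)oxy]-4-[(trimethylsilyl)ethynyl]cyclopentan-1-one, via alkynylalane 3 (not isolated), via aluminium enolate 4 (not isolated)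
Conditions: 2, AlMe3, Et3N (cat.), heptane, 50 °C; then 1, Ni(acac)2 (cat.), i-Bu2AlH (cat.), Et2O, −5 °C; aq. NH4Cl
Reagents that add atoms: none
Why: Nickel-catalysed conjugate addition of a dimethylaluminium acetylide (zerovalent nickel from Ni(acac)2 and i-Bu2AlH) to an s-trans cyclic enone; the alkynyl group enters the β-carbon (future C7) anti to the bulky silyloxy group on the neighbouring carbon, so the purchased stereocentre sets C7.

Step 2
Reactants: 5 (3S,4R)-3-[(tert-butyldimethylsilyl)oxy]-4-[(trimethylsilyl)ethynyl]cyclopentan-1-one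
Product: 6 (S)-4-[(trimethylsilyl)ethynyl]cyclopent-2-en-1-one
Conditions: DBU, CH2Cl2, 0 °C
Reagents that add atoms: none
Why: E1cB β-elimination of silanolate from the β-silyloxy ketone gives the enone C2(=O)–C5=C6 and leaves the propargylic C7 as the only stereocentre.

Step 3
Reactants: 6 (S)-4-[(trimethylsilyl)ethynyl]cyclopent-2-en-1-one
Product: 7 trimethyl({(3R,4S)-3-methyl-4-[(trimethylsilyl)ethynyl]cyclopent-1-en-1-yl}oxy)silane
Conditions: MeMgBr, CuBr·SMe2 (cat.), Me3SiCl, HMPA, THF, −78 °C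
Reagents that add atoms: methylmagnesium bromide C[Mg]Br; chlorotrimethylsilane C[Si](C)(C)Cl
Why: Copper-catalysed, chlorosilane-accelerated conjugate addition of the Grignard reagent places the C6 methyl group and traps the enolate regiospecifically as the silyl enol ether; the new CH centre (methyl anti to alkynyl) is of no consequence because it becomes sp2 in step 4.

Step 4
Reactants: 7 trimethyl({(3R,4S)-3-methyl-4-[(trimethylsilyl)ethynyl]cyclopent-1-en-1-yl}oxy)silane
Product: 8 (S)-3-methyl-4-[(trimethylsilyl)ethynyl]cyclopent-2-en-1-one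
Conditions: Pd(OAc)2 (cat.), O2 (1 atm), DMSO, 40 °C
Reagents that add atoms: none
Why: Saegusa–Ito dehydrogenation of the regiodefined silyl enol ether (palladium enolate, β-hydride elimination, reoxidation by O2) gives the β-methyl enone without touching the γ-stereocentre C7.

Step 5
Reactants: 8 (S)-3-methyl-4-[(trimethylsilyl)ethynyl]cyclopent-2-en-1-one; 9 3-bromoprop-1-ene (allyl bromide)
Product: 11 (4S,5S)-3-methyl-5-(prop-2-en-1-yl)-4-[(trimethylsilyl)ethynyl]cyclopent-2-en-1-one, via lithium dienolate 10 (not isolated)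
Conditions: LiN(i-Pr)2, THF, −78 °C; then 9, DMPU, −78 to −30 °C
Reagents that add atoms: none
Why: Kinetic α'-deprotonation gives the cross-conjugated lithium dienolate, whose SN2 alkylation at C1 should occur anti to the adjacent alkynyl group (trans product); the allyl group is the masked 2-oxopropyl chain.

Step 6
Reactants: 11 (4S,5S)-3-methyl-5-(prop-2-en-1-yl)-4-[(trimethylsilyl)ethynyl]cyclopent-2-en-1-one
Product: 13 (4S,5R)-3-methyl-5-(prop-2-en-1-yl)-4-[(trimethylsilyl)ethynyl]cyclopent-2-en-1-one, via lithium dienolate 12 (not isolated)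
Conditions: LiN(i-Pr)2, THF, −78 °C; then 2,6-di-tert-butyl-4-methylphenol, THF, −78 °C
Reagents that add atoms: none
Why: Deprotonation to the planar dienolate and kinetic C-protonation by the hindered phenol from the face opposite to the C7 alkynyl group should invert C1 and give the contra-thermodynamic cis isomer, as in the kinetic protonation of 2,3-disubstituted cyclopentanone enolates.

Step 7
Reactants: 13 (4S,5R)-3-methyl-5-(prop-2-en-1-yl)-4-[(trimethylsilyl)ethynyl]cyclopent-2-en-1-one; 14 5-bromo-2-methylpent-2-ene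
Product: 16 trimethyl({(3R,4S,5R)-3-methyl-3-(4-methylpent-3-en-1-yl)-5-(prop-2-en-1-yl)-4-[(trimethylsilyl)ethynyl]cyclopent-1-en-1-yl}oxy)silane, via Grignard reagent 15 (not isolated)
Conditions: 14, Mg, THF, 25 °C; then CuBr·SMe2 (cat.), Me3SiCl, HMPA, 13, THF, −78 °C; Et3N, pentane
Reagents that add atoms: chlorotrimethylsilane C[Si](C)(C)Cl
Why: Copper-catalysed, chlorosilane-accelerated conjugate addition to the β,β-disubstituted enone creates the quaternary C6 with the new chain anti to the cis C7 alkynyl and C1 allyl groups, hence methyl cis to both, and delivers the C2=C5 silyl enol ether regiospecifically.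

Step 8
Reactants: 16 trimethyl({(3R,4S,5R)-3-methyl-3-(4-methylpent-3-en-1-yl)-5-(prop-2-en-1-yl)-4-[(trimethylsilyl)ethynyl]cyclopent-1-en-1-yl}oxy)silane; 17 ethyl prop-2-ynoate (ethyl propiolate)
Product: 19 ethyl (3R,4S,5S)-5-methyl-5-(4-methylpent-3-en-1-yl)-3-(prop-2-en-1-yl)-2-[(trimethylsilyl)oxy]-4-[(trimethylsilyl)ethynyl]cyclohepta-1,6-diene-1-carboxylate, via siloxycyclobutene 18 (not isolated)
Conditions: 17, HNTf2 (cat.), CH2Cl2, −78 °C; Et3N; then toluene, 80 °C
Reagents that add atoms: none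
Why: The silyl triflimide formed from HNTf2 activates the propiolate, the enol ether carbon C5 adds to its β-carbon (Mukaiyama–Michael) and the allenoate closes onto the silyloxocarbenium carbon C2 to give the 1-siloxybicyclo[3.2.0]hept-6-ene 18, whose push–pull cyclobutene (siloxy donor on C2, ester acceptor on C3) then opens thermally by 4π electrocyclic cleavage of the C2–C5 bond, so that C3 and C4 stand between C2 and C5. The closest known reaction type is the Lewis-acid-catalysed [2+2] cycloaddition of cyclic silyl enol ethers with propiolates followed by cyclobutene opening, a known two-carbon ring enlargement of cycloalkanones. The only ring closed is the cyclobutene, stepwise, by a 4-(enolexo)-exo-trig attack of the allenoate carbon on C2; the seven-membered ring is not closed but arises by breaking the bond shared by the four- and five-membered rings. The two bridgehead centres of 18 (cis fusion enforced by the small ring, face chosen anti to the C1 allyl group) are erased on opening, so no new stereocentre persists and C1, C6 and C7 are not touched. The step needs regiocontrol (ester carbon next to C2), which the polarity of enol ether and propiolate and the C2=C5 position fixed in step 7 secure, and chemoselectivity over the trisubstituted alkene, the terminal alkene and the silylalkyne, which the far higher nucleophilicity of the silyl enol ether at −78 °C should secure.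

Step 9
Reactants: 19 ethyl (3R,4S,5S)-5-methyl-5-(4-methylpent-3-en-1-yl)-3-(prop-2-en-1-yl)-2-[(trimethylsilyl)oxy]-4-[(trimethylsilyl)ethynyl]cyclohepta-1,6-diene-1-carboxylate
Product: 21 (5S,6S,7R)-2-(hydroxymethyl)-5-methyl-5-(4-methylpent-3-en-1-yl)-7-(prop-2-en-1-yl)-6-[(trimethylsilyl)ethynyl]cyclohept-2-en-1-one, via dienol silyl ether alcohol 20 (not isolated)
Conditions: i-Bu2AlH, CH2Cl2, −78 °C; aq. potassium sodium tartrate; then Bu4NF, AcOH, THF, −78 to 0 °C; Et3N (cat.), CH2Cl2, 25 °C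
Reagents that add atoms: none
Why: 1,2-Reduction of the β-siloxy dienoate (the C2 ketone stays masked as its silyl enol ether) turns the ester carbon into CH2OH; buffered fluoride then cleaves the O–Si bond and protonation at C5, completed by amine-mediated conjugation, should give the 2-(hydroxymethyl)enone, acid being avoided so that the allylic hydroxyl cannot ionise with help of the enol ether.

Step 10
Reactants: 21 (5S,6S,7R)-2-(hydroxymethyl)-5-methyl-5-(4-methylpent-3-en-1-yl)-7-(prop-2-en-1-yl)-6-[(trimethylsilyl)ethynyl]cyclohept-2-en-1-one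
Product: 22 (5S,6S,7R)-2-(hydroxymethyl)-5-methyl-5-(4-methylpent-3-en-1-yl)-7-(2-oxopropyl)-6-[(trimethylsilyl)ethynyl]cyclohept-2-en-1-one
Conditions: PdCl2 (cat.), CuCl, O2 (1 atm), DMF/H2O, 25 °C
Reagents that add atoms: water O
Why: Tsuji–Wacker oxidation: Markovnikov hydroxypalladation of the terminal alkene and β-hydride elimination give the methyl ketone, while the trisubstituted alkene, the enone and the silyl-capped alkyne should be inert.

Step 11
Reactants: 22 (5S,6S,7R)-2-(hydroxymethyl)-5-methyl-5-(4-methylpent-3-en-1-yl)-7-(2-oxopropyl)-6-[(trimethylsilyl)ethynyl]cyclohept-2-en-1-one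
Product: 23 (5S,6S,7R)-6-ethynyl-2-(hydroxymethyl)-5-methyl-5-(4-methylpent-3-en-1-yl)-7-(2-oxopropyl)cyclohept-2-en-1-one
Conditions: Bu4NF, AcOH, THF, 0 to 25 °C
Reagents that add atoms: none
Why: Fluoride-induced protodesilylation of the alkynylsilane; the acetic acid buffer keeps the medium non-basic so that the epimerisable C1 centre and the 1,4-diketone should survive.

Step 12
Reactants: 23 (5S,6S,7R)-6-ethynyl-2-(hydroxymethyl)-5-methyl-5-(4-methylpent-3-en-1-yl)-7-(2-oxopropyl)cyclohept-2-en-1-one; 24 3-methylbut-2-enoic acid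
Product: 25 (5S,6S,7R)-2-(hydroxymethyl)-5-methyl-5-(4-methylpent-3-en-1-yl)-6-{(Z)-2-[(3-methylbut-2-enoyl)oxy]ethenyl}-7-(2-oxopropyl)cyclohept-2-en-1-one
Conditions: 24, Ru(η3-CH2CMeCH2)2(Ph2P(CH2)4PPh2) (cat.), toluene, 50 °C
Reagents that add atoms: none
Why: Ruthenium-catalysed anti-Markovnikov addition of the carboxylic acid to the terminal alkyne through a vinylidene complex of divalent ruthenium should give the (Z)-enol ester by trans addition, leaving the trisubstituted and conjugated alkenes untouched.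

Step 13
Reactants: 25 (5S,6S,7R)-2-(hydroxymethyl)-5-methyl-5-(4-methylpent-3-en-1-yl)-6-{(Z)-2-[(3-methylbut-2-enoyl)oxy]ethenyl}-7-(2-oxopropyl)cyclohept-2-en-1-one
Product: 26 (5S,6S,7R)-5-[(2E)-4-hydroperoxy-4-methylpent-2-en-1-yl]-2-(hydroxymethyl)-5-methyl-6-{(Z)-2-[(3-methylbut-2-enoyl)oxy]ethenyl}-7-(2-oxopropyl)cyclohept-2-en-1-one (CNP0283385.3)
Conditions: O2, 5,10,15,20-tetraphenylporphyrin (cat.), visible light, CH2Cl2, 0 °C
Reagents that add atoms: dioxygen O=O
Why: Schenck ene reaction of singlet oxygen at the electron-rich trisubstituted alkene: abstraction of an allylic methylene hydrogen moves the double bond to the (E)-disubstituted position and puts the hydroperoxide on the tertiary carbon; the secondary hydroperoxide from methyl-hydrogen abstraction is expected as a separable regioisomer, and the electron-poor enone, senecioate and enol ester alkenes should not compete.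

**Compound list**

1 | (S)-4-[(tert-butyldimethylsilyl)oxy]cyclopent-2-en-1-one | O=C1C[C@H](O[Si](C)(C)C(C)(C)C)C=C1 | starting material
2 | ethynyltrimethylsilane | C#C[Si](C)(C)C | starting material
3 | dimethyl[(trimethylsilyl)ethynyl]aluminium | C[Al](C)C#C[Si](C)(C)C | intermediate
4 | dimethylaluminium enolate of 5 (O–Al on C2, C2=C1; silyloxy and alkynyl trans) | C[Al](C)OC=1C[C@H](O[Si](C)(C)C(C)(C)C)[C@@H](C#C[Si](C)(C)C)C=1 | intermediate
5 | (3S,4R)-3-[(tert-butyldimethylsilyl)oxy]-4-[(trimethylsilyl)ethynyl]cyclopentan-1-one | O=C1C[C@H](O[Si](C)(C)C(C)(C)C)[C@@H](C#C[Si](C)(C)C)C1 | intermediate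
6 | (S)-4-[(trimethylsilyl)ethynyl]cyclopent-2-en-1-one | O=C1C=C[C@@H](C#C[Si](C)(C)C)C1 | intermediate
7 | trimethyl({(3R,4S)-3-methyl-4-[(trimethylsilyl)ethynyl]cyclopent-1-en-1-yl}oxy)silane | C[Si](C)(C)OC1=C[C@H](C)[C@@H](C#C[Si](C)(C)C)C1 | intermediate
8 | (S)-3-methyl-4-[(trimethylsilyl)ethynyl]cyclopent-2-en-1-one | O=C1C=C(C)[C@@H](C#C[Si](C)(C)C)C1 | intermediate
9 | 3-bromoprop-1-ene | C=CCBr | starting material
10 | lithium dienolate of 8 (O–Li on C2; C2=C1 and C5=C6) | [Li]OC=1C=C(C)[C@@H](C#C[Si](C)(C)C)C=1 | intermediate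
11 | (4S,5S)-3-methyl-5-(prop-2-en-1-yl)-4-[(trimethylsilyl)ethynyl]cyclopent-2-en-1-one (allyl trans to alkynyl) | C=CC[C@@H]1C(=O)C=C(C)[C@H]1C#C[Si](C)(C)C | intermediate
12 | lithium dienolate of 11 (O–Li on C2; C2=C1 and C5=C6) | [Li]OC=1C=C(C)[C@@H](C#C[Si](C)(C)C)C=1CC=C | intermediate
13 | (4S,5R)-3-methyl-5-(prop-2-en-1-yl)-4-[(trimethylsilyl)ethynyl]cyclopent-2-en-1-one (allyl cis to alkynyl) | C=CC[C@H]1C(=O)C=C(C)[C@H]1C#C[Si](C)(C)C | intermediate
14 | 5-bromo-2-methylpent-2-ene | CC(C)=CCCBr | starting material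
15 | (4-methylpent-3-en-1-yl)magnesium bromide | CC(C)=CCC[Mg]Br | intermediate
16 | trimethyl({(3R,4S,5R)-3-methyl-3-(4-methylpent-3-en-1-yl)-5-(prop-2-en-1-yl)-4-[(trimethylsilyl)ethynyl]cyclopent-1-en-1-yl}oxy)silane | C=CC[C@H]1C(O[Si](C)(C)C)=C[C@](C)(CCC=C(C)C)[C@H]1C#C[Si](C)(C)C | intermediate
17 | ethyl prop-2-ynoate | C#CC(=O)OCC | starting material
18 | ethyl 4-methyl-4-(4-methylpent-3-en-1-yl)-2-(prop-2-en-1-yl)-1-[(trimethylsilyl)oxy]-3-[(trimethylsilyl)ethynyl]bicyclo[3.2.0]hept-6-ene-7-carboxylate (cis-fused, cyclobutene on the face opposite to allyl and alkynyl; other centres as in 16) | C=CC[C@H]1[C@]2(O[Si](C)(C)C)C(C(=O)OCC)=C[C@@H]2[C@](C)(CCC=C(C)C)[C@H]1C#C[Si](C)(C)C | intermediate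
19 | ethyl (3R,4S,5S)-5-methyl-5-(4-methylpent-3-en-1-yl)-3-(prop-2-en-1-yl)-2-[(trimethylsilyl)oxy]-4-[(trimethylsilyl)ethynyl]cyclohepta-1,6-diene-1-carboxylate | C=CC[C@H]1C(O[Si](C)(C)C)=C(C(=O)OCC)C=C[C@](C)(CCC=C(C)C)[C@H]1C#C[Si](C)(C)C | intermediate
20 | {(3R,4S,5S)-5-methyl-5-(4-methylpent-3-en-1-yl)-3-(prop-2-en-1-yl)-2-[(trimethylsilyl)oxy]-4-[(trimethylsilyl)ethynyl]cyclohepta-1,6-dien-1-yl}methanol | C=CC[C@H]1C(O[Si](C)(C)C)=C(CO)C=C[C@](C)(CCC=C(C)C)[C@H]1C#C[Si](C)(C)C | intermediate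
21 | (5S,6S,7R)-2-(hydroxymethyl)-5-methyl-5-(4-methylpent-3-en-1-yl)-7-(prop-2-en-1-yl)-6-[(trimethylsilyl)ethynyl]cyclohept-2-en-1-one | C=CC[C@H]1C(=O)C(CO)=CC[C@](C)(CCC=C(C)C)[C@H]1C#C[Si](C)(C)C | intermediate
22 | (5S,6S,7R)-2-(hydroxymethyl)-5-methyl-5-(4-methylpent-3-en-1-yl)-7-(2-oxopropyl)-6-[(trimethylsilyl)ethynyl]cyclohept-2-en-1-one | CC(=O)C[C@H]1C(=O)C(CO)=CC[C@](C)(CCC=C(C)C)[C@H]1C#C[Si](C)(C)C | intermediate
23 | (5S,6S,7R)-6-ethynyl-2-(hydroxymethyl)-5-methyl-5-(4-methylpent-3-en-1-yl)-7-(2-oxopropyl)cyclohept-2-en-1-one | CC(=O)C[C@H]1C(=O)C(CO)=CC[C@](C)(CCC=C(C)C)[C@H]1C#C | intermediate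
24 | 3-methylbut-2-enoic acid | CC(C)=CC(=O)O | starting material
25 | (5S,6S,7R)-2-(hydroxymethyl)-5-methyl-5-(4-methylpent-3-en-1-yl)-6-{(Z)-2-[(3-methylbut-2-enoyl)oxy]ethenyl}-7-(2-oxopropyl)cyclohept-2-en-1-one | CC(=O)C[C@H]1C(=O)C(CO)=CC[C@](C)(CCC=C(C)C)[C@H]1/C=C\OC(=O)C=C(C)C | intermediate
26 | (5S,6S,7R)-5-[(2E)-4-hydroperoxy-4-methylpent-2-en-1-yl]-2-(hydroxymethyl)-5-methyl-6-{(Z)-2-[(3-methylbut-2-enoyl)oxy]ethenyl}-7-(2-oxopropyl)cyclohept-2-en-1-one | CC(=O)C[C@H]1C(=O)C(CO)=CC[C@](C)(C/C=C/C(C)(C)OO)[C@H]1/C=C\OC(=O)C=C(C)C | target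

**Total steps:** 13. **Longest linear sequence:** 13 steps (from 1).

**Steps most likely to fail, with fallbacks**

Step 8. The cycloaddition may stop after the first C–C bond (silyl loss before four-membered ring closure gives an open-chain alkenoate), or the silyloxocarbenium ion may be intercepted by the trisubstituted side-chain alkene. The fallback keeps the two-carbon enlargement but runs it without a cationic intermediate. Compound 16 is desilylated (Bu4NF, AcOH, THF, −78 °C) to the ketone (2R,3S,4S)-4-methyl-4-(4-methylpent-3-en-1-yl)-2-(prop-2-en-1-yl)-3-[(trimethylsilyl)ethynyl]cyclopentan-1-one F1. Condensation with pyrrolidine (molecular sieves, benzene) should give the less substituted enamine 1-{(3R,4S,5R)-3-methyl-3-(4-methylpent-3-en-1-yl)-5-(prop-2-en-1-yl)-4-[(trimethylsilyl)ethynyl]cyclopent-1-en-1-yl}pyrrolidine F2. Its thermal [2+2] cycloaddition with 17 and spontaneous cyclobutene opening (the classical enamine–propiolate ring enlargement) should give the dienamine ester ethyl (3R,4S,5S)-5-methyl-5-(4-methylpent-3-en-1-yl)-3-(prop-2-en-1-yl)-2-(pyrrolidin-1-yl)-4-[(trimethylsilyl)ethynyl]cyclohepta-1,6-diene-1-carboxylate F3. Mild aqueous acid (AcOH, NaOAc, H2O) releases the β-keto ester, drawn as its enol ethyl (3R,4S,5S)-2-hydroxy-5-methyl-5-(4-methylpent-3-en-1-yl)-3-(prop-2-en-1-yl)-4-[(trimethylsilyl)ethynyl]cyclohepta-1,6-diene-1-carboxylate F4, and O-silylation (Me3SiCl, Et3N) comes back to the route at 19.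

Step 6. Deprotonation may occur at the C6 methyl group (γ) instead of C1, O-protonation may be followed by unselective ketonisation, and the slim alkynyl group may discriminate the faces poorly, all of which leave the trans isomer. The fallback sets out from 8 and forms the C1 enolate by conjugate addition instead of deprotonation. LiN(i-Pr)2 and dimethylmethylideneammonium iodide give the Mannich base (4S,5R)-5-[(dimethylamino)methyl]-3-methyl-4-[(trimethylsilyl)ethynyl]cyclopent-2-en-1-one F5. N-Methylation and elimination (MeI; NaHCO3) give the exocyclic enone (R)-3-methyl-5-methylidene-4-[(trimethylsilyl)ethynyl]cyclopent-2-en-1-one F6. Copper-catalysed 1,4-addition of vinylmagnesium bromide (CuBr·SMe2, THF, −78 °C) to the unhindered exocyclic enone builds the allyl group and generates the C1 enolate regiospecifically, and its protonation in the flask by the hindered phenol at −78 °C comes back to the route at 13.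

Step 12. Vinylidene formation at the hindered, α-branched alkyne may be slow, and Markovnikov addition or erosion of the Z geometry may compete. The fallback sets out from 23 and fixes the alkene geometry before the C–O bond is made. Iodination (N-iodosuccinimide, AgNO3 (cat.), acetone) gives the iodoalkyne (5S,6S,7R)-2-(hydroxymethyl)-6-(iodoethynyl)-5-methyl-5-(4-methylpent-3-en-1-yl)-7-(2-oxopropyl)cyclohept-2-en-1-one F7. cis-Reduction with diimide (2-nitrobenzenesulfonohydrazide, Et3N, THF/i-PrOH) gives the vinyl iodide (5S,6R,7R)-2-(hydroxymethyl)-6-[(Z)-2-iodoethenyl]-5-methyl-5-(4-methylpent-3-en-1-yl)-7-(2-oxopropyl)cyclohept-2-en-1-one F8. Copper-catalysed C–O coupling with 24 (CuI, N,N′-dimethylethylenediamine, Cs2CO3, toluene, 80 °C), which retains the alkene geometry, comes back to the route at 25.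

**Further compounds**

F1 | step 8 | (2R,3S,4S)-4-methyl-4-(4-methylpent-3-en-1-yl)-2-(prop-2-en-1-yl)-3-[(trimethylsilyl)ethynyl]cyclopentan-1-one | C=CC[C@H]1C(=O)C[C@](C)(CCC=C(C)C)[C@H]1C#C[Si](C)(C)C
F2 | step 8 | 1-{(3R,4S,5R)-3-methyl-3-(4-methylpent-3-en-1-yl)-5-(prop-2-en-1-yl)-4-[(trimethylsilyl)ethynyl]cyclopent-1-en-1-yl}pyrrolidine | C=CC[C@H]1C(N2CCCC2)=C[C@](C)(CCC=C(C)C)[C@H]1C#C[Si](C)(C)C
F3 | step 8 | ethyl (3R,4S,5S)-5-methyl-5-(4-methylpent-3-en-1-yl)-3-(prop-2-en-1-yl)-2-(pyrrolidin-1-yl)-4-[(trimethylsilyl)ethynyl]cyclohepta-1,6-diene-1-carboxylate | C=CC[C@H]1C(N2CCCC2)=C(C(=O)OCC)C=C[C@](C)(CCC=C(C)C)[C@H]1C#C[Si](C)(C)C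
F4 | step 8 | ethyl (3R,4S,5S)-2-hydroxy-5-methyl-5-(4-methylpent-3-en-1-yl)-3-(prop-2-en-1-yl)-4-[(trimethylsilyl)ethynyl]cyclohepta-1,6-diene-1-carboxylate | C=CC[C@H]1C(O)=C(C(=O)OCC)C=C[C@](C)(CCC=C(C)C)[C@H]1C#C[Si](C)(C)C
F5 | step 6 | (4S,5R)-5-[(dimethylamino)methyl]-3-methyl-4-[(trimethylsilyl)ethynyl]cyclopent-2-en-1-one | CN(C)C[C@@H]1C(=O)C=C(C)[C@H]1C#C[Si](C)(C)C
F6 | step 6 | (R)-3-methyl-5-methylidene-4-[(trimethylsilyl)ethynyl]cyclopent-2-en-1-one | C=C1C(=O)C=C(C)[C@H]1C#C[Si](C)(C)C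
F7 | step 12 | (5S,6S,7R)-2-(hydroxymethyl)-6-(iodoethynyl)-5-methyl-5-(4-methylpent-3-en-1-yl)-7-(2-oxopropyl)cyclohept-2-en-1-one | CC(=O)C[C@H]1C(=O)C(CO)=CC[C@](C)(CCC=C(C)C)[C@H]1C#CI
F8 | step 12 | (5S,6R,7R)-2-(hydroxymethyl)-6-[(Z)-2-iodoethenyl]-5-methyl-5-(4-methylpent-3-en-1-yl)-7-(2-oxopropyl)cyclohept-2-en-1-one | CC(=O)C[C@H]1C(=O)C(CO)=CC[C@](C)(CCC=C(C)C)[C@H]1/C=C\I
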